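**Retrosynthetic overview**

- The strategy rests on the two A-rings being the same 2,3-dioxygenated phenol: the upper ring A is bonded to C4 through C4a (ortho to O1), the lower ring A through C6′ (para to O1′).
- The C4–C6′ bond and the upper pyran ring (C4–C4a, O1–C2) are therefore cut in one operation to two molecules of 2,3-bis(benzyloxy)phenol and one cis-aryl epoxy aldehyde that supplies C2–C3–C4.
- Ring order: the upper ring C closes in the key step; the lower ring C closes afterwards at the free phenol (O1′–C2′ by asymmetric propargylic etherification, C4′–C4a′ by 6-endo hydroarylation). Its 3′,4′-trans diol comes from the flav-3-ene through bromohydrin and syn-epoxide, and hydrogenolysis ends the route.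
- The epoxy aldehyde comes from 4-hydroxybenzaldehyde (Z-olefination, reduction, Sharpless epoxidation, oxidation); the phenol comes from 2,3-dihydroxybenzaldehyde.

Key step: step 10

Remark on the chemistry: ring B of the upper unit is carried as its benzylsulfonate (phenylmethanesulfonate) and not as a benzyl ether. A para-benzyloxyphenyl cis-epoxide would ionise at C2, whereas the sulfonate is electron-withdrawing and is assumed to fall in the final hydrogenolysis, as is known for this protecting group. Flavan numbering is used, with primed locants for the lower unit.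

Step 1
Reactants: 1 4-hydroxybenzaldehyde
Product: 2 4-formylphenyl phenylmethanesulfonate
Conditions: BnSO2Cl, Et3N, CH2Cl2, 0 °C
Reagents that add atoms: phenylmethanesulfonyl chloride, O=S(=O)(Cl)Cc1ccccc1
Why: O-sulfonylation of the phenol gives an electron-poor, hydrogenolysable stand-in for a benzyl ether that will keep the later aryl epoxide from ionising.

Step 2
Reactants: 2 4-formylphenyl phenylmethanesulfonate
Product: 3 methyl (2Z)-3-{4-[(benzylsulfonyl)oxy]phenyl}prop-2-enoate
Conditions: (CF3CH2O)2P(O)CH2CO2Me, KN(SiMe3)2, 18-crown-6, THF, −78 °C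
Reagents that add atoms: methyl bis(2,2,2-trifluoroethyl)phosphonoacetate, COC(=O)CP(=O)(OCC(F)(F)F)OCC(F)(F)F
Why: Still–Gennari olefination, in which the electron-poor phosphonate collapses fast and irreversibly to the (Z)-cinnamate, the base being consumed by the phosphonate before 2 is added so that the sulfonate CH2 is left alone.

Step 3
Reactants: 3 methyl (2Z)-3-{4-[(benzylsulfonyl)oxy]phenyl}prop-2-enoate
Product: 4 4-[(1Z)-3-hydroxyprop-1-en-1-yl]phenyl phenylmethanesulfonate
Conditions: iBu2AlH (2.5 equiv), CH2Cl2, −78 °C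
Reagents that add atoms: none
Why: 1,2-reduction of the enoate by the aluminium hydride at low temperature should leave the (Z)-alkene and the aryl sulfonate untouched.

Step 4
Reactants: 4 4-[(1Z)-3-hydroxyprop-1-en-1-yl]phenyl phenylmethanesulfonate
Product: 5 [(2R,3S)-3-{4-[(benzylsulfonyl)oxy]phenyl}oxiran-2-yl]methanol (cis-epoxy alcohol)
Conditions: tBuOOH, Ti(OiPr)4 (20 mol %), D-(−)-diisopropyl tartrate (26 mol %), 4 Å molecular sieves, CH2Cl2, −20 °C
Reagents that add atoms: tert-butyl hydroperoxide, CC(C)(C)OO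
Why: Sharpless asymmetric epoxidation, in which the (Z)-alkene gives the cis-epoxide stereospecifically and the D-(−)-tartrate complex sets both centres as (2R,3S) (the L-(+)-ester gives the 2S,3R series); (Z)-aryl allylic alcohols react slowly and with lower selectivity, so any material of the wrong hand is removed by recrystallising 5 or later as a diastereomer.

Step 5
Reactants: 5 [(2R,3S)-3-{4-[(benzylsulfonyl)oxy]phenyl}oxiran-2-yl]methanol
Product: 6 (2S,3S)-3-{4-[(benzylsulfonyl)oxy]phenyl}oxirane-2-carbaldehyde (cis-epoxy aldehyde)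
Conditions: Dess–Martin periodinane, CH2Cl2, 0 °C to rt
Reagents that add atoms: none
Why: Dess–Martin oxidation of the primary alcohol under non-basic conditions should give the cis-epoxy aldehyde without epimerisation at the carbon next to the carbonyl group, the aldehyde being used at once.

Step 6
Reactants: 7 2,3-dihydroxybenzaldehyde
Product: 8 2,3-bis(benzyloxy)benzaldehyde
Conditions: BnBr, K2CO3, DMF, 60 °C
Reagents that add atoms: benzyl bromide, BrCc1ccccc1
Why: Williamson ether synthesis on both phenolic hydroxyls, chosen because the two adjacent hydroxyls of pyrogallol itself cannot be benzylated selectively.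

Step 7
Reactants: 8 2,3-bis(benzyloxy)benzaldehyde
Product: 10 2,3-bis(benzyloxy)phenol, via aryl formate 9 (not isolated)
Conditions: mCPBA, CH2Cl2, rt; then K2CO3 (cat.), MeOH, rt
Reagents that add atoms: 3-chloroperoxybenzoic acid, OOC(=O)c1cccc(Cl)c1
Why: Baeyer–Villiger (Dakin-type) oxidation, in which the electron-rich ortho-alkoxyaryl group migrates to oxygen and the formate is then methanolysed to the phenol.

Step 8
Reactants: 11 3,4-bis(benzyloxy)benzaldehyde
Product: 12 rac-1-[3,4-bis(benzyloxy)phenyl]prop-2-yn-1-ol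
Conditions: HC≡CMgBr, THF, 0 °C; then H2O
Reagents that add atoms: ethynylmagnesium bromide, C#C[Mg]Br
Why: Grignard addition to the aldehyde, the racemic alcohol being sufficient because the later substitution passes through a planar copper allenylidene.

Step 9
Reactants: 12 rac-1-[3,4-bis(benzyloxy)phenyl]prop-2-yn-1-ol
Product: 13 rac-1-[3,4-bis(benzyloxy)phenyl]prop-2-yn-1-yl acetate
Conditions: Ac2O, Et3N, DMAP (cat.), CH2Cl2, 0 °C
Reagents that add atoms: acetic anhydride, CC(=O)OC(C)=O
Why: DMAP-catalysed acylation installs the leaving group for the propargylic substitution.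

Step 10
Reactants: 10 2,3-bis(benzyloxy)phenol (two molecules are built in); 6 (2S,3S)-3-{4-[(benzylsulfonyl)oxy]phenyl}oxirane-2-carbaldehyde
Product: 17 4-[(2R,3R,4S)-7,8-bis(benzyloxy)-4-[2,3-bis(benzyloxy)-4-hydroxyphenyl]-3-hydroxy-3,4-dihydro-2H-chromen-2-yl]phenyl phenylmethanesulfonate (2,3-cis-3,4-trans), via magnesium bis(aryloxide) 14 (not isolated), via epoxy carbinol 15 (not isolated), via flavan-3,4-diol 16 (not isolated)
Conditions: 10 (2.0 equiv), Bu2Mg (1.0 equiv), toluene, 0 °C; 6 (1.0 equiv), CH2Cl2, −30 °C to rt; then 10 (1.0 equiv), CF3CO2H, (CF3)2CHOH, 0 °C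
Reagents that add atoms: none
Why: Proposed new method: the magnesium aryloxide 14 binds the aldehyde of 6 and delivers it to its own ortho carbon through a six-membered chelate (C4–C4a, carbinol 15), the magnesium-bound phenoxide oxygen then opens the chelated epoxide at the benzylic carbon in a 6-endo-tet closure of the pyran ring (O1–C2, diol 16), and CF3CO2H finally ionises the C4 hydroxyl to a cation stabilised by O1 and the para 7-benzyloxy group, which a second molecule of 10 captures through its carbon para to OH (C4–C6′); the three stages are known separately but not as one operation. The closest known reactions are the ortho-hydroxyalkylation of magnesium phenoxides with aldehydes, the metal-assisted opening of 2,3-epoxy alcohols at the carbon remote from the carbinol together with the 6-endo cyclisation of 2-hydroxyaryl aryl epoxides, and the acid-mediated C4 arylation of flavan-3,4-diols. C2 is set by SN2 inversion at the (3S) epoxide carbon, which turns the cis-epoxide into the 2,3-cis flavan while C3 keeps its oxygen, and C4 is set on the cyclic cation by attack anti to the C3 hydroxyl and the C2 aryl group (3,4-trans), so the mixed configuration of the first carbinol does not matter. Ortho attack of the first molecule is secured by the chelate, halide-free magnesium leaves no external nucleophile for the epoxide, and the electron-poor benzylsulfonyloxy group on ring B keeps C2 from ionising, so that inversion instead of scrambling is expected and the ring should close before acid is added. Para attack of the second molecule rests on the free hydroxyl as the strongest donor, helped by the ortho benzyloxy group, and an excess of 10 limits attack of the cation on the product phenol.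

Step 11
Reactants: 17 the 4-arylflavan-3-ol phenol from step 10; 13 rac-1-[3,4-bis(benzyloxy)phenyl]prop-2-yn-1-yl acetate
Product: 18 (1S)-propargylic aryl ether of 17 (phenolic oxygen bonded to C1 of 1-[3,4-bis(benzyloxy)phenyl]prop-2-yne)
Conditions: CuOTf·1/2C6H6 (5 mol %), chiral 2,6-bis(oxazolinyl)pyridine (pybox) ligand (10 mol %), iPr2NEt, ClCH2CH2Cl, −20 °C
Reagents that add atoms: none
Why: copper-catalysed asymmetric propargylic etherification through a monovalent copper allenylidene, the phenoxide adding to the face left open by the pybox ligand, whose antipode is chosen (on phenol 10 as a model) to give the (S) ether, while the acidic phenol should outcompete the hindered C3 hydroxyl.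

Step 12
Reactants: 18 (1S)-propargylic aryl ether of 17
Product: 19 flav-3-ene (lower ring closed to the (2′S)-2-[3,4-bis(benzyloxy)phenyl]-7,8-bis(benzyloxy)-2H-chromene bonded through C6′ to C4 of the upper unit of 17)
Conditions: Ph3PAuNTf2 (3 mol %), CH2Cl2, 0 °C to rt
Reagents that add atoms: none
Why: gold-catalysed intramolecular hydroarylation of an aryl propargyl ether, in which the only free carbon ortho to the ether oxygen (future C4a′, para to the 7′-benzyloxy group) attacks the activated alkyne 6-endo-dig and protodeauration gives the 2H-chromene without touching the C2′–O bond, so C2′ keeps its configuration.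

Step 13
Reactants: 19 flav-3-ene
Product: 20 bromohydrin (lower ring 2′R,3′S,4′R: 3′-Br trans to the C2′ aryl group and 4′-OH cis to it)
Conditions: NBS, THF/H2O, −10 °C
Reagents that add atoms: N-bromosuccinimide, O=C1CCC(=O)N1Br; water, O
Why: bromohydrin formation, in which bromine adds to the electron-rich C3′=C4′ bond on the face away from the C2′ aryl group and water opens the bromonium ion at the benzylic C4′ from the other face, the enol-ether-like alkene reacting far faster than the arene rings.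

Step 14
Reactants: 20 bromohydrin
Product: 22 lower-ring (2′R,3′R,4′S)-3′,4′-diol (hexa-O-benzyl benzylsulfonate of the target), via cis-epoxide 21 (not isolated)
Conditions: K2CO3, THF/H2O, rt
Reagents that add atoms: water, O
Why: Williamson-type closure, in which the C4′ alkoxide displaces bromide with inversion at C3′ and so places the epoxide oxygen on the face of the C2′ aryl group, followed by hydrolysis of the activated benzylic epoxide by attack of water at C4′ anti to the C3′ oxygen to give the 2′,3′-cis-3′,4′-trans diol, which is also the solvolytically favoured C4′ epimer of this flavan-3,4-diol type.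

Step 15
Reactants: 22 hexa-O-benzyl benzylsulfonate of the target
Product: 23 (2R,3R,4S)-4-[(2R,3R,4S)-2-(3,4-dihydroxyphenyl)-3,4,7,8-tetrahydroxy-3,4-dihydro-2H-chromen-6-yl]-2-(4-hydroxyphenyl)-3,4-dihydro-2H-chromene-3,7,8-triol (target)
Conditions: H2 (1 atm), Pd(OH)2/C, THF/EtOAc, rt
Reagents that add atoms: none
Why: catalytic hydrogenolysis should cleave the six aryl benzyl ethers and the benzylsulfonate (benzylic C–S cleavage, then loss of SO2) in a neutral medium chosen to spare the benzylic C4′ hydroxyl, and it touches no stereocentre.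

**Compound list**

1 | 4-hydroxybenzaldehyde | O=Cc1ccc(O)cc1 | starting material
2 | 4-formylphenyl phenylmethanesulfonate | O=Cc1ccc(OS(=O)(=O)Cc2ccccc2)cc1 | intermediate
3 | methyl (2Z)-3-{4-[(benzylsulfonyl)oxy]phenyl}prop-2-enoate | COC(=O)/C=C\c1ccc(OS(=O)(=O)Cc2ccccc2)cc1 | intermediate
4 | 4-[(1Z)-3-hydroxyprop-1-en-1-yl]phenyl phenylmethanesulfonate | OC/C=C\c1ccc(OS(=O)(=O)Cc2ccccc2)cc1 | intermediate
5 | [(2R,3S)-3-{4-[(benzylsulfonyl)oxy]phenyl}oxiran-2-yl]methanol (cis) | OC[C@H]1O[C@H]1c1ccc(OS(=O)(=O)Cc2ccccc2)cc1 | intermediate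
6 | (2S,3S)-3-{4-[(benzylsulfonyl)oxy]phenyl}oxirane-2-carbaldehyde (cis) | O=C[C@H]1O[C@H]1c1ccc(OS(=O)(=O)Cc2ccccc2)cc1 | intermediate
7 | 2,3-dihydroxybenzaldehyde | O=Cc1cccc(O)c1O | starting material
8 | 2,3-bis(benzyloxy)benzaldehyde | O=Cc1cccc(OCc2ccccc2)c1OCc1ccccc1 | intermediate
9 | 2,3-bis(benzyloxy)phenyl formate | O=COc1cccc(OCc2ccccc2)c1OCc1ccccc1 | intermediate (not isolated)
10 | 2,3-bis(benzyloxy)phenol | Oc1cccc(OCc2ccccc2)c1OCc1ccccc1 | intermediate
11 | 3,4-bis(benzyloxy)benzaldehyde | O=Cc1ccc(OCc2ccccc2)c(OCc2ccccc2)c1 | starting material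
12 | rac-1-[3,4-bis(benzyloxy)phenyl]prop-2-yn-1-ol | C#CC(O)c1ccc(OCc2ccccc2)c(OCc2ccccc2)c1 | intermediate
13 | rac-1-[3,4-bis(benzyloxy)phenyl]prop-2-yn-1-yl acetate | C#CC(OC(C)=O)c1ccc(OCc2ccccc2)c(OCc2ccccc2)c1 | intermediate
14 | magnesium bis[2,3-bis(benzyloxy)phenoxide] | [Mg+2].[O-]c1cccc(OCc2ccccc2)c1OCc1ccccc1.[O-]c1cccc(OCc2ccccc2)c1OCc1ccccc1 | intermediate (not isolated)
15 | 4-[(2S,3R)-3-{[3,4-bis(benzyloxy)-2-hydroxyphenyl](hydroxy)methyl}oxiran-2-yl]phenyl phenylmethanesulfonate (cis-epoxide; both carbinol epimers; present as its magnesium chelate) | Oc1c(OCc2ccccc2)c(OCc2ccccc2)ccc1C(O)[C@H]1O[C@H]1c1ccc(OS(=O)(=O)Cc2ccccc2)cc1 | intermediate (not isolated)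
16 | 4-[(2R,3R)-7,8-bis(benzyloxy)-3,4-dihydroxy-3,4-dihydro-2H-chromen-2-yl]phenyl phenylmethanesulfonate (2,3-cis; both C4 epimers; present as its magnesium diolate) | O=S(=O)(Cc1ccccc1)Oc1ccc([C@H]2Oc3c(ccc(OCc4ccccc4)c3OCc3ccccc3)C(O)[C@H]2O)cc1 | intermediate (not isolated)
17 | 4-[(2R,3R,4S)-7,8-bis(benzyloxy)-4-[2,3-bis(benzyloxy)-4-hydroxyphenyl]-3-hydroxy-3,4-dihydro-2H-chromen-2-yl]phenyl phenylmethanesulfonate (2,3-cis-3,4-trans) | O=S(=O)(Cc1ccccc1)Oc1ccc([C@H]2Oc3c(ccc(OCc4ccccc4)c3OCc3ccccc3)[C@H](c3ccc(O)c(OCc4ccccc4)c3OCc3ccccc3)[C@H]2O)cc1 | intermediate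
18 | 17 with its phenolic oxygen bearing the (1S)-1-[3,4-bis(benzyloxy)phenyl]prop-2-yn-1-yl group | O=S(=O)(Cc1ccccc1)Oc1ccc([C@H]2Oc3c(ccc(OCc4ccccc4)c3OCc3ccccc3)[C@H](c3ccc(O[C@H](c4ccc(OCc5ccccc5)c(OCc5ccccc5)c4)C#C)c(OCc4ccccc4)c3OCc3ccccc3)[C@H]2O)cc1 | intermediate
19 | flav-3-ene: upper unit as in 17, bonded at C4 to C6′ of (2′S)-2-[3,4-bis(benzyloxy)phenyl]-7,8-bis(benzyloxy)-2H-chromene | O=S(=O)(Cc1ccccc1)Oc1ccc([C@H]2Oc3c(ccc(OCc4ccccc4)c3OCc3ccccc3)[C@H](c3cc4c(c(OCc5ccccc5)c3OCc3ccccc3)O[C@H](c3ccc(OCc5ccccc5)c(OCc5ccccc5)c3)C=C4)[C@H]2O)cc1 | intermediate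
20 | bromohydrin of 19: lower ring (2′R,3′S,4′R)-3′-bromo-4′-hydroxy, Br trans and OH cis to the C2′ aryl group | O=S(=O)(Cc1ccccc1)Oc1ccc([C@H]2Oc3c(ccc(OCc4ccccc4)c3OCc3ccccc3)[C@H](c3cc4c(c(OCc5ccccc5)c3OCc3ccccc3)O[C@H](c3ccc(OCc5ccccc5)c(OCc5ccccc5)c3)[C@@H](Br)[C@@H]4O)[C@H]2O)cc1 | intermediate
21 | lower-ring 3′,4′-epoxide on the face of the C2′ aryl group (2′R,3′R,4′R) | O=S(=O)(Cc1ccccc1)Oc1ccc([C@H]2Oc3c(ccc(OCc4ccccc4)c3OCc3ccccc3)[C@H](c3cc4c(c(OCc5ccccc5)c3OCc3ccccc3)O[C@H](c3ccc(OCc5ccccc5)c(OCc5ccccc5)c3)[C@@H]5O[C@H]45)[C@H]2O)cc1 | intermediate (not isolated)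
22 | hexa-O-benzyl benzylsulfonate of the target: lower ring (2′R,3′R,4′S)-3′,4′-diol (2′,3′-cis-3′,4′-trans) | O=S(=O)(Cc1ccccc1)Oc1ccc([C@H]2Oc3c(ccc(OCc4ccccc4)c3OCc3ccccc3)[C@H](c3cc4c(c(OCc5ccccc5)c3OCc3ccccc3)O[C@H](c3ccc(OCc5ccccc5)c(OCc5ccccc5)c3)[C@H](O)[C@H]4O)[C@H]2O)cc1 | intermediate
23 | (2R,3R,4S)-4-[(2R,3R,4S)-2-(3,4-dihydroxyphenyl)-3,4,7,8-tetrahydroxy-3,4-dihydro-2H-chromen-6-yl]-2-(4-hydroxyphenyl)-3,4-dihydro-2H-chromene-3,7,8-triol | Oc1ccc([C@H]2Oc3c(ccc(O)c3O)[C@H](c3cc4c(c(O)c3O)O[C@H](c3ccc(O)c(O)c3)[C@H](O)[C@H]4O)[C@H]2O)cc1 | target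

**Step count**

Total steps: 15. Longest linear sequence: 11 steps (steps 1–5, 10, 11–15).

**Steps most likely to fail**

Risk 1, step 10 (proposed new method). The C4 carbinol may ionise before the pyran ring has closed, so that C4 is set under acyclic control. The second phenol may attack through its ortho carbon, or the epoxide may open 5-exo. The fallback uses known chemistry only, sets out from 2 and 10 and returns at 17. Aldehyde 2 is ethynylated (HC≡CMgBr, THF, −78 °C) to the propargylic alcohol F1 and acetylated to the acetate F2. Copper-catalysed asymmetric etherification of 10 with F2 under the conditions of step 11 gives the (S)-propargylic ether F3, and Ph3PAuNTf2 closes it to the flav-3-ene F4. NBS in aqueous THF gives the bromohydrin F5. K2CO3 in aqueous THF gives the cis-epoxide F6 and, by hydrolysis, the 2,3-cis-3,4-trans diol F7, which is one C4 epimer of 16. F7 and 10 with CF3CO2H in (CF3)2CHOH then give 17 by the known C4 arylation of a flavan-3,4-diol.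

Risk 2, step 11. The electron-rich phenol ring may be propargylated at carbon, or an uncatalysed SN1 substitution of the electron-rich acetate may erode the control at C2′. The fallback sets out from 17 and 11 and returns at 19, so that step 12 is bypassed as well. Aldehyde 11 is homologated with Ph3P=CHCHO to the cinnamaldehyde F8. Phenol 17, F8 and PhB(OH)2 with propionic acid in hot toluene should condense at the free ortho carbon, and 6π-electrocyclisation of the ortho-quinone methide gives flav-3-ene 19 together with its C2′ epimer F9. F9 is removed by chromatography, which is possible because the upper unit is already enantioenriched.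

Risk 3, step 15. Hydrogenolysis of the activated benzylic C4′–O bond may compete with debenzylation, and the sulfur dioxide set free may slow the catalyst. The fallback sets out from 22 and returns at 23. MnO2 in CH2Cl2 should oxidise only the benzylic C4′ hydroxyl of 22 to the ketone F10, which has no reducible benzylic C–O bond. Hydrogenolysis over Pd(OH)2/C then gives the free phenolic dihydroflavonol F11. NaBH4 in ethanol reduces the ketone; the expected 3′,4′-cis alcohol F12 is equilibrated at C4′ in dilute aqueous acid to the 3′,4′-trans diol 23, the epimerisation known for this class of flavan-3,4-diols.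

Further compounds
F1 | step 10 | rac-4-(1-hydroxyprop-2-yn-1-yl)phenyl phenylmethanesulfonate | C#CC(O)c1ccc(OS(=O)(=O)Cc2ccccc2)cc1
F2 | step 10 | rac-1-{4-[(benzylsulfonyl)oxy]phenyl}prop-2-yn-1-yl acetate | C#CC(OC(C)=O)c1ccc(OS(=O)(=O)Cc2ccccc2)cc1
F3 | step 10 | 4-{(1S)-1-[2,3-bis(benzyloxy)phenoxy]prop-2-yn-1-yl}phenyl phenylmethanesulfonate | C#C[C@H](Oc1cccc(OCc2ccccc2)c1OCc1ccccc1)c1ccc(OS(=O)(=O)Cc2ccccc2)cc1
F4 | step 10 | 4-[(2S)-7,8-bis(benzyloxy)-2H-chromen-2-yl]phenyl phenylmethanesulfonate | O=S(=O)(Cc1ccccc1)Oc1ccc([C@H]2Oc3c(ccc(OCc4ccccc4)c3OCc3ccccc3)C=C2)cc1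
F5 | step 10 | bromohydrin of F4 (3-Br trans to the C2 aryl group, 4-OH cis to it) | O=S(=O)(Cc1ccccc1)Oc1ccc([C@H]2Oc3c(ccc(OCc4ccccc4)c3OCc3ccccc3)[C@@H](O)[C@@H]2Br)cc1
F6 | step 10 | 3,4-epoxide of F4 on the face of the C2 aryl group | O=S(=O)(Cc1ccccc1)Oc1ccc([C@H]2Oc3c(ccc(OCc4ccccc4)c3OCc3ccccc3)[C@H]5O[C@@H]25)cc1
F7 | step 10 | 4-[(2R,3R,4S)-7,8-bis(benzyloxy)-3,4-dihydroxy-3,4-dihydro-2H-chromen-2-yl]phenyl phenylmethanesulfonate (2,3-cis-3,4-trans epimer of 16) | O=S(=O)(Cc1ccccc1)Oc1ccc([C@H]2Oc3c(ccc(OCc4ccccc4)c3OCc3ccccc3)[C@H](O)[C@H]2O)cc1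
F8 | step 11 | (2E)-3-[3,4-bis(benzyloxy)phenyl]prop-2-enal | O=C/C=C/c1ccc(OCc2ccccc2)c(OCc2ccccc2)c1
F9 | step 11 | C2′ epimer of 19 | O=S(=O)(Cc1ccccc1)Oc1ccc([C@H]2Oc3c(ccc(OCc4ccccc4)c3OCc3ccccc3)[C@H](c3cc4c(c(OCc5ccccc5)c3OCc3ccccc3)O[C@@H](c3ccc(OCc5ccccc5)c(OCc5ccccc5)c3)C=C4)[C@H]2O)cc1
F10 | step 15 | C4′ ketone of 22 (2′,3′-cis-3′-hydroxyflavan-4′-one) | O=S(=O)(Cc1ccccc1)Oc1ccc([C@H]2Oc3c(ccc(OCc4ccccc4)c3OCc3ccccc3)[C@H](c3cc4c(c(OCc5ccccc5)c3OCc3ccccc3)O[C@H](c3ccc(OCc5ccccc5)c(OCc5ccccc5)c3)[C@H](O)C4=O)[C@H]2O)cc1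
F11 | step 15 | fully deprotected C4′ ketone | Oc1ccc([C@H]2Oc3c(ccc(O)c3O)[C@H](c3cc4c(c(O)c3O)O[C@H](c3ccc(O)c(O)c3)[C@H](O)C4=O)[C@H]2O)cc1
F12 | step 15 | C4′ epimer of 23 (3′,4′-cis diol) | Oc1ccc([C@H]2Oc3c(ccc(O)c3O)[C@H](c3cc4c(c(O)c3O)O[C@H](c3ccc(O)c(O)c3)[C@H](O)[C@@H]4O)[C@H]2O)cc1
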